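**Retrosynthetic overview**
1. Siphonein ⇒ buffered desilylation, Steglich esterification of the 19-OH with (2E)-dodec-2-enoic acid, and selective removal of a primary TES ether.
2. C9=C10 enone ⇒ acetate elimination of an aldol; the key C9–C10 bond comes from an intermolecular aldol addition of the lithium enolate of a ring-β C13 ketone (C1–C9, C19) to a ring-ε C27 polyenal (C10–C7').
3. Ketone ⇒ (4R,6R)-actinol: enol triflate, carbonylation, reduction, allylic sulfone, addition to 3-(triethylsilyloxy)propanal, oxidation, desulfonylation.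
4. Polyenal ⇒ racemic α-ionone: C2 olefination, allylic oxidation, CBS reduction with diastereomer separation, C15 phosphonium salt + C10 dialdehyde Wittig, C2 Weinreb extension.
5. No ring is formed in the route: ring β comes intact from actinol and ring ε from α-ionone.

Assumption: (4R,6R)-actinol is bought as the enantiopure industrial zeaxanthin intermediate, and the enone C=C is taken as the large group in the oxazaborolidine reduction of step 14.

Abbreviations: TBS = tert-butyldimethylsilyl, TES = triethylsilyl, TBSO/TESO = the corresponding silyloxy groups, Tf = trifluoromethanesulfonyl. Carotenoid locants (C7, C9, C19, C3', C6') are used for the chain.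

**Route**

Step 1
Reactants: 1 (4R,6R)-4-hydroxy-2,2,6-trimethylcyclohexan-1-one
Product: 2 (4R,6R)-4-(TBSO)-2,2,6-trimethylcyclohexan-1-one
Conditions: TBSCl, imidazole, DMF, rt
Reagents that add atoms: tert-butyldimethylsilyl chloride, CC(C)(C)[Si](C)(C)Cl
Why: Imidazole-promoted silylation of the unhindered secondary alcohol is high-yielding and leaves the C4 carbinol configuration (the future C3 of ring β) untouched.

Step 2
Reactants: 2 (4R,6R)-4-(TBSO)-2,2,6-trimethylcyclohexan-1-one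
Product: 4 (4R)-4-(TBSO)-2,6,6-trimethylcyclohex-1-en-1-yl trifluoromethanesulfonate, via lithium enolate 3 (not isolated)
Conditions: LiN(iPr)2, THF, −78 to 0 °C; then PhNTf2, 0 °C to rt
Reagents that add atoms: N-phenylbis(trifluoromethanesulfonimide), O=S(=O)(N(c1ccccc1)S(=O)(=O)C(F)(F)F)C(F)(F)F
Why: The ketone has a single α-hydrogen (C2 is quaternary), so deprotonation gives one tetrasubstituted enolate that PhNTf2 traps on oxygen (enol triflate formation); the C6 stereocentre is erased on purpose and C4 is not affected.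

Step 3
Reactants: 4 (4R)-4-(TBSO)-2,6,6-trimethylcyclohex-1-en-1-yl trifluoromethanesulfonate
Product: 5 methyl (4R)-4-(TBSO)-2,6,6-trimethylcyclohex-1-ene-1-carboxylate
Conditions: Pd(OAc)2 (5 mol %), PPh3 (10 mol %), CO (1 atm), Et3N, MeOH/DMF, 60 °C
Reagents that add atoms: carbon monoxide, [C-]#[O+]; methanol, CO
Why: Palladium-catalysed methoxycarbonylation of the vinyl triflate (oxidative addition, CO insertion, methanolysis) installs C7 on the hindered ring carbon without needing a bulky carbon nucleophile.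

Step 4
Reactants: 5 methyl (4R)-4-(TBSO)-2,6,6-trimethylcyclohex-1-ene-1-carboxylate
Product: 6 [(4R)-4-(TBSO)-2,6,6-trimethylcyclohex-1-en-1-yl]methanol
Conditions: iBu2AlH (2.5 equiv), CH2Cl2, −78 to 0 °C; aq. potassium sodium tartrate
Reagents that add atoms: none
Why: iBu2AlH reduces the conjugated ester (1,2-reduction, twice) to the primary allylic alcohol and does not touch the silyl ether or the tetrasubstituted alkene.

Step 5
Reactants: 6 [(4R)-4-(TBSO)-2,6,6-trimethylcyclohex-1-en-1-yl]methanol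
Product: 7 (4R)-1-(bromomethyl)-4-(TBSO)-2,6,6-trimethylcyclohex-1-ene
Conditions: CBr4, PPh3, CH2Cl2, 0 °C
Reagents that add atoms: carbon tetrabromide, BrC(Br)(Br)Br
Why: Appel bromination converts the primary allylic alcohol under neutral conditions, so the silyl ether survives and substitution stays at the primary carbon.

Step 6
Reactants: 7 (4R)-1-(bromomethyl)-4-(TBSO)-2,6,6-trimethylcyclohex-1-ene
Product: 8 (4R)-4-(TBSO)-2,6,6-trimethyl-1-[(phenylsulfonyl)methyl]cyclohex-1-ene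
Conditions: PhSO2Na, DMF, rt
Reagents that add atoms: sodium benzenesulfinate, [Na+].[O-]S(=O)c1ccccc1
Why: SN2 S-alkylation of the sulfinate at the primary allylic bromide gives the cyclogeranyl-type sulfone, which is also the thermodynamically preferred regioisomer.

Step 7
Reactants: 9 propane-1,3-diol
Product: 10 3-(triethylsilyloxy)propan-1-ol
Conditions: 9 (3 equiv), TESCl (1 equiv), imidazole, CH2Cl2, 0 °C
Reagents that add atoms: chlorotriethylsilane, CC[Si](CC)(CC)Cl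
Why: Statistical monosilylation with a threefold excess of the cheap diol gives mainly the mono-TES ether, and the excess diol is washed out with water.

Step 8
Reactants: 10 3-(triethylsilyloxy)propan-1-ol
Product: 11 3-(triethylsilyloxy)propanal
Conditions: Dess–Martin periodinane, pyridine, CH2Cl2, 0 °C to rt
Reagents that add atoms: none
Why: Dess–Martin oxidation under pyridine buffer stops at the aldehyde and is mild enough for the acid-sensitive primary TES ether.

Step 9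
Reactants: 8 (4R)-4-(TBSO)-2,6,6-trimethyl-1-[(phenylsulfonyl)methyl]cyclohex-1-ene; 11 3-(triethylsilyloxy)propanal
Product: 13 1-[(4R)-4-(TBSO)-2,6,6-trimethylcyclohex-1-en-1-yl]-1-(phenylsulfonyl)-4-(TESO)butan-2-ol (diastereomer mixture), via lithiated sulfone 12 (not isolated)
Conditions: n-BuLi, THF, −78 °C; then 11, −78 °C; H2O quench
Reagents that add atoms: none
Why: The sulfonyl-stabilised allylic carbanion adds to the aldehyde through its α-carbon (the first stage of a Julia-type coupling) and forms the C7–C8 bond; the two new stereocentres form as a mixture that is removed in steps 10 and 11.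

Step 10
Reactants: 13 1-[(4R)-4-(TBSO)-2,6,6-trimethylcyclohex-1-en-1-yl]-1-(phenylsulfonyl)-4-(TESO)butan-2-ol
Product: 14 1-[(4R)-4-(TBSO)-2,6,6-trimethylcyclohex-1-en-1-yl]-1-(phenylsulfonyl)-4-(TESO)butan-2-one (C1 epimer mixture)
Conditions: Dess–Martin periodinane, pyridine, CH2Cl2, rt
Reagents that add atoms: none
Why: Dess–Martin oxidation of the secondary alcohol gives the β-keto sulfone under neutral conditions, and the remaining sulfone-bearing stereocentre is an epimer mixture that is removed in step 11.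

Step 11
Reactants: 14 1-[(4R)-4-(TBSO)-2,6,6-trimethylcyclohex-1-en-1-yl]-1-(phenylsulfonyl)-4-(TESO)butan-2-one
Product: 15 1-[(4R)-4-(TBSO)-2,6,6-trimethylcyclohex-1-en-1-yl]-4-(TESO)butan-2-one
Conditions: SmI2 (2.5 equiv), THF/MeOH, −78 °C
Reagents that add atoms: none
Why: SmI2 cleaves the C–S bond of α-sulfonyl ketones by single-electron transfer at −78 °C (reductive desulfonylation) and methanol protonates the samarium enolate, which leaves the β-silyloxy ketone and the ring alkene intact.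

Step 12
Reactants: 16 (±)-α-ionone
Product: 17 ethyl (2E,4E)-3-methyl-5-(2,6,6-trimethylcyclohex-2-en-1-yl)penta-2,4-dienoate (racemic)
Conditions: NaH, triethyl phosphonoacetate, THF, 0 °C to rt; chromatography
Reagents that add atoms: triethyl phosphonoacetate, CCOC(=O)CP(=O)(OCC)OCC
Why: Horner–Wadsworth–Emmons olefination of the methyl ketone gives mainly the 2E ester (the minor 2Z isomer is removed on silica) and the mild phosphonate anion does not move the ring double bond.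

Step 13
Reactants: 17 ethyl (2E,4E)-3-methyl-5-(2,6,6-trimethylcyclohex-2-en-1-yl)penta-2,4-dienoate
Product: 18 ethyl (2E,4E)-3-methyl-5-(2,6,6-trimethyl-4-oxocyclohex-2-en-1-yl)penta-2,4-dienoate (racemic)
Conditions: t-BuOOH (70 % aq, 5 equiv), dirhodium tetrakis(caprolactamate) Rh2(C6H10NO)4 (1 mol %), K2CO3, CH2Cl2, rt
Reagents that add atoms: tert-butyl hydroperoxide, CC(C)(C)OO
Why: Dirhodium-catalysed allylic oxidation with t-BuOOH converts the ring allylic CH2 into the enone, by analogy with the established conversion of α-ionone derivatives into their 3-oxo compounds.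

Step 14
Reactants: 18 ethyl (2E,4E)-3-methyl-5-(2,6,6-trimethyl-4-oxocyclohex-2-en-1-yl)penta-2,4-dienoate
Product: 19 ethyl (2E,4E)-5-[(1R,4R)-4-hydroxy-2,6,6-trimethylcyclohex-2-en-1-yl]-3-methylpenta-2,4-dienoate
Conditions: (S)-1-methyl-3,3-diphenyltetrahydro-1H,3H-pyrrolo[1,2-c][1,3,2]oxazaborole (0.5 equiv), catecholborane (1.5 equiv), toluene, −78 °C; chromatography
Reagents that add atoms: none
Why: Corey–Bakshi–Shibata reduction is reagent-controlled, so the new C4 carbinol is R in both enantiomers of 18; the (1R) half gives the trans (1R,4R) alcohol 19 and the (1S) half gives the cis (1S,4R) diastereomer that is removed on silica, which fixes both ring-ε stereocentres (C3' and C6').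

Step 15
Reactants: 19 ethyl (2E,4E)-5-[(1R,4R)-4-hydroxy-2,6,6-trimethylcyclohex-2-en-1-yl]-3-methylpenta-2,4-dienoate
Product: 20 ethyl (2E,4E)-5-[(1R,4R)-4-(TBSO)-2,6,6-trimethylcyclohex-2-en-1-yl]-3-methylpenta-2,4-dienoate
Conditions: TBSCl, imidazole, DMF, rt
Reagents that add atoms: tert-butyldimethylsilyl chloride, CC(C)(C)[Si](C)(C)Cl
Why: Silylation of the allylic secondary alcohol proceeds with retention and protects it from ionisation, oxidation and acylation in all later steps.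

Step 16
Reactants: 20 ethyl (2E,4E)-5-[(1R,4R)-4-(TBSO)-2,6,6-trimethylcyclohex-2-en-1-yl]-3-methylpenta-2,4-dienoate
Product: 21 (2E,4E)-5-[(1R,4R)-4-(TBSO)-2,6,6-trimethylcyclohex-2-en-1-yl]-3-methylpenta-2,4-dien-1-ol
Conditions: iBu2AlH (2.5 equiv), CH2Cl2, −78 °C; aq. potassium sodium tartrate
Reagents that add atoms: none
Why: iBu2AlH gives clean 1,2-reduction of the dienoate to the dienol without conjugate reduction or loss of the silyl ether.

Step 17
Reactants: 21 (2E,4E)-5-[(1R,4R)-4-(TBSO)-2,6,6-trimethylcyclohex-2-en-1-yl]-3-methylpenta-2,4-dien-1-ol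
Product: 23 {(2E,4E)-5-[(1R,4R)-4-(TBSO)-2,6,6-trimethylcyclohex-2-en-1-yl]-3-methylpenta-2,4-dien-1-yl}triphenylphosphonium bromide, via allylic bromide 22 (not isolated)
Conditions: CBr4, PPh3 (1.1 equiv), CH2Cl2, −20 °C; then PPh3 (1.5 equiv), rt
Reagents that add atoms: carbon tetrabromide, BrC(Br)(Br)Br; triphenylphosphine, c1ccc(cc1)P(c1ccccc1)c1ccccc1
Why: Appel bromination under neutral conditions followed by SN2 quaternisation of PPh3 in the same flask avoids the acidic PPh3·HBr route, which would ionise the allylic silyl ether.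

Step 18
Reactants: 23 {(2E,4E)-5-[(1R,4R)-4-(TBSO)-2,6,6-trimethylcyclohex-2-en-1-yl]-3-methylpenta-2,4-dien-1-yl}triphenylphosphonium bromide; 24 (2E,4E,6E)-2,7-dimethylocta-2,4,6-trienedial
Product: 26 (2E,4E,6E,8E,10E,12E)-13-[(1R,4R)-4-(TBSO)-2,6,6-trimethylcyclohex-2-en-1-yl]-2,7,11-trimethyltrideca-2,4,6,8,10,12-hexaenal, via phosphorus ylide 25 (not isolated)
Conditions: 24 (1.5 equiv), NaOMe, MeOH/CH2Cl2, 0 °C to rt; then I2 (1 mol %), CH2Cl2, daylight
Reagents that add atoms: none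
Why: Wittig olefination of the excess dialdehyde by the semi-stabilised allylic ylide forms C11'=C12' once (the classic C15 + C10 carotenoid coupling), and iodine-catalysed equilibration converts the Z isomer into the all-E aldehyde.

Step 19
Reactants: 26 (2E,4E,6E,8E,10E,12E)-13-[(1R,4R)-4-(TBSO)-2,6,6-trimethylcyclohex-2-en-1-yl]-2,7,11-trimethyltrideca-2,4,6,8,10,12-hexaenal
Product: 27 (2E,4E,6E,8E,10E,12E,14E)-N-methoxy-N,4,9,13-tetramethyl-15-[(1R,4R)-4-(TBSO)-2,6,6-trimethylcyclohex-2-en-1-yl]pentadeca-2,4,6,8,10,12,14-heptaenamide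
Conditions: NaH, diethyl [2-(methoxy(methyl)amino)-2-oxoethyl]phosphonate, THF, 0 °C to rt
Reagents that add atoms: diethyl [2-(methoxy(methyl)amino)-2-oxoethyl]phosphonate, CCOP(=O)(CC(=O)N(C)OC)OCC
Why: The Horner–Wadsworth–Emmons reaction with the Weinreb amide phosphonate adds C11 and C10 with high E selectivity and cannot over-homologate.

Step 20
Reactants: 27 (2E,4E,6E,8E,10E,12E,14E)-N-methoxy-N,4,9,13-tetramethyl-15-[(1R,4R)-4-(TBSO)-2,6,6-trimethylcyclohex-2-en-1-yl]pentadeca-2,4,6,8,10,12,14-heptaenamide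
Product: 28 (2E,4E,6E,8E,10E,12E,14E)-4,9,13-trimethyl-15-[(1R,4R)-4-(TBSO)-2,6,6-trimethylcyclohex-2-en-1-yl]pentadeca-2,4,6,8,10,12,14-heptaenal
Conditions: iBu2AlH (1.2 equiv), THF, −78 °C; aq. potassium sodium tartrate
Reagents that add atoms: none
Why: Hydride addition to the Weinreb amide gives a chelated aluminium hemiaminal that collapses to the aldehyde only on work-up, so the reduction stops at the C10 aldehyde.

Step 21
Reactants: 15 1-[(4R)-4-(TBSO)-2,6,6-trimethylcyclohex-1-en-1-yl]-4-(TESO)butan-2-one; 28 (2E,4E,6E,8E,10E,12E,14E)-4,9,13-trimethyl-15-[(1R,4R)-4-(TBSO)-2,6,6-trimethylcyclohex-2-en-1-yl]pentadeca-2,4,6,8,10,12,14-heptaenal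
Product: 30 (3R,3'R,6'R)-3,3'-bis(TBSO)-10-hydroxy-19-(TESO)-7,8,9,10-tetrahydro-β,ε-caroten-8-one (C9/C10 diastereomer mixture), via lithium enolate 29 (not isolated)
Conditions: 15 (1.3 equiv), LiN(iPr)2 (1.25 equiv), THF, −78 °C, 20 min; then 28, −78 °C, 30 min; AcOH quench at −78 °C
Reagents that add atoms: none
Why: Kinetic deprotonation by LiN(iPr)2 is expected at C9 because the C7 hydrogens are shielded by the tetrasubstituted ring carbon with its flanking methyl groups and cannot align with the ring π-system, and the lithium enolate then adds 1,2 to the polyenal at −78 °C faster than it can expel the β-silyloxy group (directed aldol addition); the new C9 and C10 stereocentres form as a mixture that is removed in step 23.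

Step 22
Reactants: 30 (3R,3'R,6'R)-3,3'-bis(TBSO)-10-hydroxy-19-(TESO)-7,8,9,10-tetrahydro-β,ε-caroten-8-one
Product: 31 (3R,3'R,6'R)-10-acetoxy-3,3'-bis(TBSO)-19-(TESO)-7,8,9,10-tetrahydro-β,ε-caroten-8-one (diastereomer mixture)
Conditions: Ac2O, pyridine, 4-(dimethylamino)pyridine (0.1 equiv), CH2Cl2, 0 °C
Reagents that add atoms: acetic anhydride, CC(=O)OC(C)=O
Why: Acylation of the secondary aldol hydroxyl turns it into a leaving group without placing an easily ionised sulfonate on the polyenylic carbon.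

Step 23
Reactants: 31 (3R,3'R,6'R)-10-acetoxy-3,3'-bis(TBSO)-19-(TESO)-7,8,9,10-tetrahydro-β,ε-caroten-8-one
Product: 32 (3R,3'R,6'R,all-E)-3,3'-bis(TBSO)-19-(TESO)-7,8-dihydro-β,ε-caroten-8-one
Conditions: DBU (1,8-diazabicyclo[5.4.0]undec-7-ene), CH2Cl2, 0 °C to rt
Reagents that add atoms: none
Why: E1cB elimination of acetate through the C9 enolate gives the fully conjugated enone as the thermodynamically favoured 9E isomer (ketone trans to the polyene chain), and acetate leaves far more readily than the C19 silyloxy group.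

Step 24
Reactants: 32 (3R,3'R,6'R,all-E)-3,3'-bis(TBSO)-19-(TESO)-7,8-dihydro-β,ε-caroten-8-one
Product: 33 (3R,3'R,6'R,all-E)-3,3'-bis(TBSO)-19-hydroxy-7,8-dihydro-β,ε-caroten-8-one
Conditions: pyridinium p-toluenesulfonate (0.2 equiv), MeOH/CH2Cl2, 0 °C
Reagents that add atoms: none
Why: Mild acid-catalysed methanolysis removes the primary TES ether much faster than the two secondary TBS ethers.

Step 25
Reactants: 33 (3R,3'R,6'R,all-E)-3,3'-bis(TBSO)-19-hydroxy-7,8-dihydro-β,ε-caroten-8-one; 34 (2E)-dodec-2-enoic acid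
Product: 35 (3R,3'R,6'R,all-E)-3,3'-bis(TBSO)-8-oxo-7,8-dihydro-β,ε-caroten-19-yl (2E)-dodec-2-enoate
Conditions: N,N'-diisopropylcarbodiimide, 4-(dimethylamino)pyridine (0.1 equiv), CH2Cl2, 0 °C
Reagents that add atoms: none
Why: Steglich esterification of the primary allylic alcohol with the free 2-enoic acid avoids the acid chloride and tertiary amine that would deconjugate the 2E double bond through a vinylketene.

Step 26
Reactants: 35 (3R,3'R,6'R,all-E)-3,3'-bis(TBSO)-8-oxo-7,8-dihydro-β,ε-caroten-19-yl (2E)-dodec-2-enoate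
Product: 36 (3R,3'R,6'R,all-E)-3,3'-dihydroxy-8-oxo-7,8-dihydro-β,ε-caroten-19-yl (2E)-dodec-2-enoate (siphonein, CNP0415260.1)
Conditions: HF·pyridine, pyridine, THF, 0 °C to rt
Reagents that add atoms: none
Why: Pyridine-buffered HF·pyridine cleaves both secondary TBS ethers by fluoride attack at silicon under non-basic conditions, so the allylic dodecenoate, the enone and the three stereocentres are untouched.

**Compound list**

1 | (4R,6R)-4-hydroxy-2,2,6-trimethylcyclohexan-1-one (actinol) | O=C1C(C)(C)C[C@H](O)C[C@H]1C | starting material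
2 | (4R,6R)-4-(tert-butyldimethylsilyloxy)-2,2,6-trimethylcyclohexan-1-one | O=C1C(C)(C)C[C@H](O[Si](C)(C)C(C)(C)C)C[C@H]1C | intermediate
3 | lithium (4R)-4-(tert-butyldimethylsilyloxy)-2,6,6-trimethylcyclohex-1-en-1-olate | [Li+].[O-]C1=C(C)C[C@@H](O[Si](C)(C)C(C)(C)C)CC1(C)C | intermediate
4 | (4R)-4-(tert-butyldimethylsilyloxy)-2,6,6-trimethylcyclohex-1-en-1-yl trifluoromethanesulfonate | O=S(=O)(OC1=C(C)C[C@@H](O[Si](C)(C)C(C)(C)C)CC1(C)C)C(F)(F)F | intermediate
5 | methyl (4R)-4-(tert-butyldimethylsilyloxy)-2,6,6-trimethylcyclohex-1-ene-1-carboxylate | COC(=O)C1=C(C)C[C@@H](O[Si](C)(C)C(C)(C)C)CC1(C)C | intermediate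
6 | [(4R)-4-(tert-butyldimethylsilyloxy)-2,6,6-trimethylcyclohex-1-en-1-yl]methanol | OCC1=C(C)C[C@@H](O[Si](C)(C)C(C)(C)C)CC1(C)C | intermediate
7 | (4R)-1-(bromomethyl)-4-(tert-butyldimethylsilyloxy)-2,6,6-trimethylcyclohex-1-ene | BrCC1=C(C)C[C@@H](O[Si](C)(C)C(C)(C)C)CC1(C)C | intermediate
8 | (4R)-4-(tert-butyldimethylsilyloxy)-2,6,6-trimethyl-1-[(phenylsulfonyl)methyl]cyclohex-1-ene | O=S(=O)(CC1=C(C)C[C@@H](O[Si](C)(C)C(C)(C)C)CC1(C)C)c1ccccc1 | intermediate
9 | propane-1,3-diol | OCCCO | starting material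
10 | 3-(triethylsilyloxy)propan-1-ol | OCCCO[Si](CC)(CC)CC | intermediate
11 | 3-(triethylsilyloxy)propanal | O=CCCO[Si](CC)(CC)CC | intermediate
12 | lithium [(4R)-4-(tert-butyldimethylsilyloxy)-2,6,6-trimethylcyclohex-1-en-1-yl](phenylsulfonyl)methanide | [Li+].O=S(=O)([CH-]C1=C(C)C[C@@H](O[Si](C)(C)C(C)(C)C)CC1(C)C)c1ccccc1 | intermediate
13 | 1-[(4R)-4-(tert-butyldimethylsilyloxy)-2,6,6-trimethylcyclohex-1-en-1-yl]-1-(phenylsulfonyl)-4-(triethylsilyloxy)butan-2-ol, mixture at C1 and C2 | OC(CCO[Si](CC)(CC)CC)C(C1=C(C)C[C@@H](O[Si](C)(C)C(C)(C)C)CC1(C)C)S(=O)(=O)c1ccccc1 | intermediate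
14 | 1-[(4R)-4-(tert-butyldimethylsilyloxy)-2,6,6-trimethylcyclohex-1-en-1-yl]-1-(phenylsulfonyl)-4-(triethylsilyloxy)butan-2-one, mixture at C1 | O=C(CCO[Si](CC)(CC)CC)C(C1=C(C)C[C@@H](O[Si](C)(C)C(C)(C)C)CC1(C)C)S(=O)(=O)c1ccccc1 | intermediate
15 | 1-[(4R)-4-(tert-butyldimethylsilyloxy)-2,6,6-trimethylcyclohex-1-en-1-yl]-4-(triethylsilyloxy)butan-2-one | O=C(CCO[Si](CC)(CC)CC)CC1=C(C)C[C@@H](O[Si](C)(C)C(C)(C)C)CC1(C)C | intermediate
16 | (±)-α-ionone, (3E)-4-(2,6,6-trimethylcyclohex-2-en-1-yl)but-3-en-2-one | CC(=O)/C=C/C1C(C)=CCCC1(C)C | starting material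
17 | ethyl (2E,4E)-3-methyl-5-(2,6,6-trimethylcyclohex-2-en-1-yl)penta-2,4-dienoate, racemic | CCOC(=O)/C=C(C)/C=C/C1C(C)=CCCC1(C)C | intermediate
18 | ethyl (2E,4E)-3-methyl-5-(2,6,6-trimethyl-4-oxocyclohex-2-en-1-yl)penta-2,4-dienoate, racemic | CCOC(=O)/C=C(C)/C=C/C1C(C)=CC(=O)CC1(C)C | intermediate
19 | ethyl (2E,4E)-5-[(1R,4R)-4-hydroxy-2,6,6-trimethylcyclohex-2-en-1-yl]-3-methylpenta-2,4-dienoate | CCOC(=O)/C=C(C)/C=C/[C@H]1C(C)=C[C@H](O)CC1(C)C | intermediate
20 | ethyl (2E,4E)-5-[(1R,4R)-4-(tert-butyldimethylsilyloxy)-2,6,6-trimethylcyclohex-2-en-1-yl]-3-methylpenta-2,4-dienoate | CCOC(=O)/C=C(C)/C=C/[C@H]1C(C)=C[C@H](O[Si](C)(C)C(C)(C)C)CC1(C)C | intermediate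
21 | (2E,4E)-5-[(1R,4R)-4-(tert-butyldimethylsilyloxy)-2,6,6-trimethylcyclohex-2-en-1-yl]-3-methylpenta-2,4-dien-1-ol | OC/C=C(C)/C=C/[C@H]1C(C)=C[C@H](O[Si](C)(C)C(C)(C)C)CC1(C)C | intermediate
22 | (2E,4E)-5-[(1R,4R)-4-(tert-butyldimethylsilyloxy)-2,6,6-trimethylcyclohex-2-en-1-yl]-3-methylpenta-2,4-dienyl bromide | BrC/C=C(C)/C=C/[C@H]1C(C)=C[C@H](O[Si](C)(C)C(C)(C)C)CC1(C)C | intermediate
23 | {(2E,4E)-5-[(1R,4R)-4-(tert-butyldimethylsilyloxy)-2,6,6-trimethylcyclohex-2-en-1-yl]-3-methylpenta-2,4-dien-1-yl}triphenylphosphonium bromide | [Br-].c1ccccc1[P+](c1ccccc1)(c1ccccc1)C/C=C(C)/C=C/[C@H]1C(C)=C[C@H](O[Si](C)(C)C(C)(C)C)CC1(C)C | intermediate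
24 | (2E,4E,6E)-2,7-dimethylocta-2,4,6-trienedial | O=C/C(C)=C/C=C/C=C(C)/C=O | starting material
25 | phosphorus ylide of 23, (2E,4E)-5-[(1R,4R)-4-(tert-butyldimethylsilyloxy)-2,6,6-trimethylcyclohex-2-en-1-yl]-3-methylpenta-2,4-dienylidene(triphenyl)phosphorane | c1ccccc1[P+](c1ccccc1)(c1ccccc1)[CH-]/C=C(C)/C=C/[C@H]1C(C)=C[C@H](O[Si](C)(C)C(C)(C)C)CC1(C)C | intermediate
26 | (2E,4E,6E,8E,10E,12E)-13-[(1R,4R)-4-(tert-butyldimethylsilyloxy)-2,6,6-trimethylcyclohex-2-en-1-yl]-2,7,11-trimethyltrideca-2,4,6,8,10,12-hexaenal | O=C/C(C)=C/C=C/C=C(C)/C=C/C=C(C)/C=C/[C@H]1C(C)=C[C@H](O[Si](C)(C)C(C)(C)C)CC1(C)C | intermediate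
27 | (2E,4E,6E,8E,10E,12E,14E)-N-methoxy-N,4,9,13-tetramethyl-15-[(1R,4R)-4-(tert-butyldimethylsilyloxy)-2,6,6-trimethylcyclohex-2-en-1-yl]pentadeca-2,4,6,8,10,12,14-heptaenamide | CON(C)C(=O)/C=C/C(C)=C/C=C/C=C(C)/C=C/C=C(C)/C=C/[C@H]1C(C)=C[C@H](O[Si](C)(C)C(C)(C)C)CC1(C)C | intermediate
28 | (2E,4E,6E,8E,10E,12E,14E)-4,9,13-trimethyl-15-[(1R,4R)-4-(tert-butyldimethylsilyloxy)-2,6,6-trimethylcyclohex-2-en-1-yl]pentadeca-2,4,6,8,10,12,14-heptaenal | O=C/C=C/C(C)=C/C=C/C=C(C)/C=C/C=C(C)/C=C/[C@H]1C(C)=C[C@H](O[Si](C)(C)C(C)(C)C)CC1(C)C | intermediate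
29 | lithium 1-[(4R)-4-(tert-butyldimethylsilyloxy)-2,6,6-trimethylcyclohex-1-en-1-yl]-4-(triethylsilyloxy)but-2-en-2-olate | [Li+].[O-]C(CC1=C(C)C[C@@H](O[Si](C)(C)C(C)(C)C)CC1(C)C)=CCO[Si](CC)(CC)CC | intermediate
30 | (3R,3'R,6'R)-3,3'-bis(tert-butyldimethylsilyloxy)-10-hydroxy-19-(triethylsilyloxy)-7,8,9,10-tetrahydro-β,ε-caroten-8-one, mixture at C9 and C10 | O=C(CC1=C(C)C[C@@H](O[Si](C)(C)C(C)(C)C)CC1(C)C)C(CO[Si](CC)(CC)CC)C(O)/C=C/C(C)=C/C=C/C=C(C)/C=C/C=C(C)/C=C/[C@H]1C(C)=C[C@H](O[Si](C)(C)C(C)(C)C)CC1(C)C | intermediate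
31 | (3R,3'R,6'R)-10-acetoxy-3,3'-bis(tert-butyldimethylsilyloxy)-19-(triethylsilyloxy)-7,8,9,10-tetrahydro-β,ε-caroten-8-one, mixture at C9 and C10 | O=C(CC1=C(C)C[C@@H](O[Si](C)(C)C(C)(C)C)CC1(C)C)C(CO[Si](CC)(CC)CC)C(OC(C)=O)/C=C/C(C)=C/C=C/C=C(C)/C=C/C=C(C)/C=C/[C@H]1C(C)=C[C@H](O[Si](C)(C)C(C)(C)C)CC1(C)C | intermediate
32 | (3R,3'R,6'R,all-E)-3,3'-bis(tert-butyldimethylsilyloxy)-19-(triethylsilyloxy)-7,8-dihydro-β,ε-caroten-8-one | CC[Si](CC)(CC)OC\C(=C/C=C/C(C)=C/C=C/C=C(C)/C=C/C=C(C)/C=C/[C@H]1C(C)=C[C@H](O[Si](C)(C)C(C)(C)C)CC1(C)C)C(=O)CC1=C(C)C[C@@H](O[Si](C)(C)C(C)(C)C)CC1(C)C | intermediate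
33 | (3R,3'R,6'R,all-E)-3,3'-bis(tert-butyldimethylsilyloxy)-19-hydroxy-7,8-dihydro-β,ε-caroten-8-one | OC\C(=C/C=C/C(C)=C/C=C/C=C(C)/C=C/C=C(C)/C=C/[C@H]1C(C)=C[C@H](O[Si](C)(C)C(C)(C)C)CC1(C)C)C(=O)CC1=C(C)C[C@@H](O[Si](C)(C)C(C)(C)C)CC1(C)C | intermediate
34 | (2E)-dodec-2-enoic acid | CCCCCCCCC/C=C/C(=O)O | starting material
35 | (3R,3'R,6'R,all-E)-3,3'-bis(tert-butyldimethylsilyloxy)-8-oxo-7,8-dihydro-β,ε-caroten-19-yl (2E)-dodec-2-enoate | CCCCCCCCC/C=C/C(=O)OC\C(=C/C=C/C(C)=C/C=C/C=C(C)/C=C/C=C(C)/C=C/[C@H]1C(C)=C[C@H](O[Si](C)(C)C(C)(C)C)CC1(C)C)C(=O)CC1=C(C)C[C@@H](O[Si](C)(C)C(C)(C)C)CC1(C)C | intermediate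
36 | (3R,3'R,6'R,all-E)-3,3'-dihydroxy-8-oxo-7,8-dihydro-β,ε-caroten-19-yl (2E)-dodec-2-enoate (siphonein) | CCCCCCCCC/C=C/C(=O)OC\C(=C/C=C/C(C)=C/C=C/C=C(C)/C=C/C=C(C)/C=C/[C@H]1C(C)=C[C@H](O)CC1(C)C)C(=O)CC1=C(C)C[C@@H](O)CC1(C)C | target

**Totals and risks**

Total step count: 26. Longest linear sequence: 15 steps (steps 1–6, 9–11 and 21–26 from 1; equally steps 12–26 from 16).

The three steps most likely to fail:

Step 21 (aldol). The ketone has two enolisable methylenes, and the C9 enolate carries a β-silyloxy group that could be expelled. Fallback: set out from the β-keto sulfone 14 instead of 15. With 2.1 equiv LiN(iPr)2 in THF at −78 °C the first deprotonation goes to the sulfonyl-activated C7, which is thereby blocked, and the second to C9. The dianion can then add to 28 only through C9, giving (3R,3'R,6'R)-3,3'-bis(TBSO)-10-hydroxy-7-(phenylsulfonyl)-19-(TESO)-7,8,9,10-tetrahydro-β,ε-caroten-8-one F1. SmI2 in THF/MeOH at −78 °C then removes the sulfonyl group and the route is rejoined at 30.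

Step 14 (oxazaborolidine reduction of a racemic enone). Both the sense and the level of reagent control on this cyclohexenone are uncertain, and they decide the enantiopurity of ring ε. Fallback: set out from 18 and reduce it without a chiral reagent (NaBH4, CeCl3·7H2O, MeOH, −78 °C). Chromatography gives racemic ethyl (2E,4E)-5-[(1R*,4R*)-4-hydroxy-2,6,6-trimethylcyclohex-2-en-1-yl]-3-methylpenta-2,4-dienoate F2. Esterification with (S)-2-methoxy-2-phenylacetic acid (N,N'-diisopropylcarbodiimide, 4-(dimethylamino)pyridine, CH2Cl2) gives two diastereomeric esters that are separated on silica. These are the wanted (1R,4R)-cyclohexenyl (S)-2-methoxy-2-phenylacetate F3 and the unwanted (1S,4S)-cyclohexenyl (S)-2-methoxy-2-phenylacetate F4, assigned from the NMR shift differences of the two esters. K2CO3 in EtOH cleaves F3 and the route is rejoined at 19.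

Step 26 (final desilylation next to the allylic ester). The 19-acyloxymethyl enone is an allylic electrophile and may not survive the long exposure needed to cleave two secondary TBS ethers. Fallback: set out from 33 and remove both TBS groups first (HF·pyridine, pyridine, THF), giving (3R,3'R,6'R,all-E)-3,19,3'-trihydroxy-7,8-dihydro-β,ε-caroten-8-one (siphonaxanthin) F5. The primary allylic 19-OH is then acylated selectively with 34 (1.0 equiv, N,N'-diisopropylcarbodiimide, 4-(dimethylamino)pyridine 0.05 equiv, CH2Cl2, −20 °C), and the route is rejoined at 36.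

**Further compounds**

F1 | step 21 | (3R,3'R,6'R)-3,3'-bis(tert-butyldimethylsilyloxy)-10-hydroxy-7-(phenylsulfonyl)-19-(triethylsilyloxy)-7,8,9,10-tetrahydro-β,ε-caroten-8-one, mixture at C7, C9 and C10 | O=C(C(C1=C(C)C[C@@H](O[Si](C)(C)C(C)(C)C)CC1(C)C)S(=O)(=O)c1ccccc1)C(CO[Si](CC)(CC)CC)C(O)/C=C/C(C)=C/C=C/C=C(C)/C=C/C=C(C)/C=C/[C@H]1C(C)=C[C@H](O[Si](C)(C)C(C)(C)C)CC1(C)C
F2 | step 14 | racemic ethyl (2E,4E)-5-[(1R*,4R*)-4-hydroxy-2,6,6-trimethylcyclohex-2-en-1-yl]-3-methylpenta-2,4-dienoate (both enantiomers written) | CCOC(=O)/C=C(C)/C=C/[C@H]1C(C)=C[C@H](O)CC1(C)C.CCOC(=O)/C=C(C)/C=C/[C@@H]1C(C)=C[C@@H](O)CC1(C)C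
F3 | step 14 | (1R,4R)-4-[(1E,3E)-5-ethoxy-3-methyl-5-oxopenta-1,3-dien-1-yl]-3,5,5-trimethylcyclohex-2-en-1-yl (S)-2-methoxy-2-phenylacetate | CCOC(=O)/C=C(C)/C=C/[C@H]1C(C)=C[C@H](OC(=O)[C@@H](OC)c2ccccc2)CC1(C)C
F4 | step 14 | (1S,4S)-4-[(1E,3E)-5-ethoxy-3-methyl-5-oxopenta-1,3-dien-1-yl]-3,5,5-trimethylcyclohex-2-en-1-yl (S)-2-methoxy-2-phenylacetate | CCOC(=O)/C=C(C)/C=C/[C@@H]1C(C)=C[C@@H](OC(=O)[C@@H](OC)c2ccccc2)CC1(C)C
F5 | step 26 | (3R,3'R,6'R,all-E)-3,19,3'-trihydroxy-7,8-dihydro-β,ε-caroten-8-one (siphonaxanthin) | OC\C(=C/C=C/C(C)=C/C=C/C=C(C)/C=C/C=C(C)/C=C/[C@H]1C(C)=C[C@H](O)CC1(C)C)C(=O)CC1=C(C)C[C@@H](O)CC1(C)C
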